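The route rests on cutting the bond between C6, the fully substituted peroxy carbon of the 1,2-dioxane (ring A), and C1' of the 10-phenyldecyl chain. Because C6 carries peroxide oxygen O1, it is a masked ketone carbon and may be trigonal when the chain arrives. One operation, hydroboration of 10-phenyldec-1-ene and B-alkyl Suzuki–Miyaura coupling, joins C1' to the C6–Br bond of an (R)-2-bromoallyl butenolide (unsaturated ring B, C4 from (S)-lactic acid). Ozone in methanol then trades the spare =CH2 for OOH and OMe. Oxa-Michael closure builds ring A and sets C3. The C6 methyl enters last, axially, which sets C6.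

Key step: step 7

Numbering used: C1 lactone carbonyl, C2 CH2, C3 CH–O2, C4 C(CH3)–O(lactone), C5 CH2, C6 quaternary carbon on O1, C1' first carbon of the chain. Ring A = 1,2-dioxane (O1, O2, C3–C6); ring B = γ-lactone.
Remark on the chemistry: 18 and 19 are assumed to form as mixtures of C6 epimers, are used as such and are written with C6 undefined.
Remark on the chemistry: a group that adds to a ring A peroxycarbenium ion ends cis to C2 across the ring. The target has the C6 methyl cis to C2, so the chain is attached first and the methyl last.

Step 1
Reactants: 1 (S)-lactic acid; 2 pivalaldehyde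
Product: 3 (2S,5S)-2-tert-butyl-5-methyl-1,3-dioxolan-4-one
Conditions: p-TsOH (cat.), pentane, reflux, Dean–Stark; recrystallisation from pentane
Reagents that add atoms: none
Why: Acid-catalysed acetalisation with azeotropic removal of water is reversible, so the lactate centre (C5 of the dioxolanone) should steer the new acetal centre C2 to the more stable cis (2S,5S) isomer, which crystallisation should free from the trans isomer (first stage of self-regeneration of stereocentres).

Step 2
Reactants: 3 (2S,5S)-2-tert-butyl-5-methyl-1,3-dioxolan-4-one; 4 2,3-dibromopropene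
Product: 6 (2S,5R)-5-(2-bromoprop-2-en-1-yl)-2-tert-butyl-5-methyl-1,3-dioxolan-4-one, via lithium enolate 5 (not isolated)
Conditions: LiN(iPr)2, THF, −78 °C; then 4, −78 → −20 °C
Reagents that add atoms: none
Why: Enolate alkylation by SN2 displacement of the allylic bromide (the vinylic C–Br bond is inert): the original centre is lost in the planar enolate 5, but the tert-butyl group on the acetal carbon shields one face, so the electrophile should enter trans to it and set the quaternary centre, the future C4, as (R).

Step 3
Reactants: 6 (2S,5R)-5-(2-bromoprop-2-en-1-yl)-2-tert-butyl-5-methyl-1,3-dioxolan-4-one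
Product: 7 (R)-4-bromo-2-methylpent-4-ene-1,2-diol
Conditions: LiAlH4, Et2O, 0 °C
Reagents that add atoms: none
Why: Hydride reduction of the activated lactone carbonyl unravels the acetal and releases the 1,2-diol together with the spent auxiliary, while the quaternary centre has no bond broken and a vinylic bromide should survive LiAlH4 at 0 °C.

Step 4
Reactants: 7 (R)-4-bromo-2-methylpent-4-ene-1,2-diol
Product: 8 (R)-4-bromo-2-hydroxy-2-methylpent-4-enal
Conditions: IBX, DMSO, rt
Reagents that add atoms: none
Why: IBX oxidation takes the primary alcohol to the aldehyde, cannot oxidise the tertiary alcohol and, unlike periodate-type oxidants, does not cleave 1,2-diols, and the aldehyde has no α-hydrogen through which C4 could be scrambled.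

Step 5
Reactants: 8 (R)-4-bromo-2-hydroxy-2-methylpent-4-enal; 9 methyl bis(2,2,2-trifluoroethyl)phosphonoacetate
Product: 11 (R)-5-(2-bromoprop-2-en-1-yl)-5-methylfuran-2(5H)-one, via Z-enoate 10 (not isolated)
Conditions: 9, KN(SiMe3)2, 18-crown-6, THF, −78 °C; then PPTS (cat.), CH2Cl2, rt
Reagents that add atoms: none
Why: Still–Gennari olefination: the electron-poor bis(trifluoroethyl) phosphonate makes elimination from the kinetic adduct fast and should give the Z-enoate 10, whose tertiary hydroxyl sits next to the ester and lactonises under mild acid to ring B in its unsaturated form without touching C4.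

Step 6
Reactants: 12 phenethylmagnesium chloride; 13 8-bromooct-1-ene
Product: 14 10-phenyldec-1-ene
Conditions: Li2CuCl4 (cat.), THF, 0 °C → rt
Reagents that add atoms: none
Why: Copper-catalysed cross-coupling of a primary alkyl Grignard reagent with a primary alkyl bromide forms the sp3–sp3 bond by way of an organocuprate, and the remote terminal alkene is a spectator.

Step 7
Reactants: 11 (R)-5-(2-bromoprop-2-en-1-yl)-5-methylfuran-2(5H)-one; 14 10-phenyldec-1-ene
Product: 16 (R)-5-methyl-5-(2-methylidene-12-phenyldodecyl)furan-2(5H)-one, via B-(10-phenyldecyl)-9-BBN 15 (not isolated)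
Conditions: 14, 9-BBN, THF, 0 °C → rt; then 11, PdCl2(dppf) (cat.), AsPh3 (cat.), Cs2CO3, DMF/H2O, rt
Reagents that add atoms: none
Why: 9-BBN adds to the terminal alkene of 14 with anti-Markovnikov selectivity and turns C1' into the nucleophilic primary alkylborane 15; zerovalent palladium inserts into the C6–Br bond of 11, Cs2CO3/water forms the borate that transmetalates, and reductive elimination forges the C6(sp2)–C1'(sp3) bond. The closest known reaction type is the B-alkyl Suzuki–Miyaura coupling of 2-bromoalk-1-enes, so no new chemistry is asked of this step. No ring is closed and no stereocentre is created: C4 is a spectator without an acidic hydrogen, and C6 is kept trigonal on purpose so that its configuration can be set later by the order in which its substituents arrive. The step needs chemoselectivity for the C–Br bond over the butenolide alkene and the lactone; this is secured by consuming all B–H before 11 is added, by the fast room-temperature transmetalation of the dppf/AsPh3 system, which should outrun a strained 4-exo Heck closure onto C3, and by the mild carbonate base. β-Hydride elimination from the alkylpalladium species is held back by the wide bite angle of dppf.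

Step 8
Reactants: 16 (R)-5-methyl-5-(2-methylidene-12-phenyldodecyl)furan-2(5H)-one
Product: 18 (5R)-5-(2-hydroperoxy-2-methoxy-12-phenyldodecyl)-5-methylfuran-2(5H)-one (both C6 epimers), via carbonyl oxide 17 (not isolated)
Conditions: O3, CH2Cl2/MeOH, NaHCO3, −78 °C, stopped at consumption of 16; N2 purge, no reductive work-up
Reagents that add atoms: ozone [O-][O+]=O; methanol CO
Why: Criegee ozonolysis in a participating solvent: the electron-rich 1,1-dialkyl alkene should react far faster than the electron-poor butenolide alkene or the arene, cycloreversion of the primary ozonide places the carbonyl oxide 17 on the dialkyl-substituted C6 and expels formaldehyde, and methanol traps 17 as the α-methoxy hydroperoxide, whose C6 epimers are both carried on because C6 becomes planar again in step 10.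

Step 9
Reactants: 18 (5R)-5-(2-hydroperoxy-2-methoxy-12-phenyldodecyl)-5-methylfuran-2(5H)-one
Product: 19 (4aR,7aR)-3-methoxy-4a-methyl-3-(10-phenyldecyl)tetrahydrofuro[3,2-c][1,2]dioxin-6(3H)-one (cis-fused rings A and B, both C6 epimers)
Conditions: Et2NH (cat.), CF3CH2OH, rt
Reagents that add atoms: none
Why: Amine-catalysed intramolecular oxa-Michael addition (6-exo-trig) of the hydroperoxide to the butenolide: the short tether through C5 lets O2 reach C3 only on the face of ring B that bears C5, so C4 sets C3 as (R) and rings A and B are cis-fused, and the acidic, weakly nucleophilic solvent protonates the lactone enolate at C2 before it can attack the O–O bond.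

Step 10
Reactants: 19 (4aR,7aR)-3-methoxy-4a-methyl-3-(10-phenyldecyl)tetrahydrofuro[3,2-c][1,2]dioxin-6(3H)-one
Product: 21 (3R,4aR,7aR)-3,4a-dimethyl-3-(10-phenyldecyl)tetrahydrofuro[3,2-c][1,2]dioxin-6(3H)-one, via peroxycarbenium triflate 20 (not isolated)
Conditions: Me3SiOTf, Me2Zn, CH2Cl2, −78 → −40 °C
Reagents that add atoms: dimethylzinc C[Zn]C
Why: Proposed new method: Me3SiOTf should strip the methoxy group from either C6 epimer of 19 to give the ring A peroxycarbenium ion 20, whose half-chair places the C4–O bond pseudoaxial and the C4 methyl pseudoequatorial, and Me2Zn, which should be inert to dialkyl peroxides and lactones at this temperature, should deliver methyl along the axial trajectory on the face that carries O(lactone) and C2, leading directly to the chair with axial C6 methyl and equatorial chain, that is (6R); the closest known reaction types are the Lewis-acid substitution of 3-alkoxy- and 3-acyloxy-1,2-dioxanes by allylsilanes and silyl enol ethers, which places the incoming group cis to the substituent across the ring, and the Me3SiOTf/dialkylzinc alkylation of 4-acetoxy-1,3-dioxanes by axial attack, but a zinc alkyl has not been shown on a peroxycarbenium ion.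

Compound list
1 | (S)-lactic acid | C[C@H](O)C(=O)O | starting material
2 | pivalaldehyde | CC(C)(C)C=O | starting material
3 | (2S,5S)-2-tert-butyl-5-methyl-1,3-dioxolan-4-one | C[C@@H]1O[C@H](C(C)(C)C)OC1=O | intermediate
4 | 2,3-dibromopropene | BrCC(Br)=C | starting material
5 | lithium enolate of 3 | CC1=C([O-])O[C@@H](C(C)(C)C)O1.[Li+] | intermediate
6 | (2S,5R)-5-(2-bromoprop-2-en-1-yl)-2-tert-butyl-5-methyl-1,3-dioxolan-4-one | C[C@]1(CC(Br)=C)O[C@H](C(C)(C)C)OC1=O | intermediate
7 | (R)-4-bromo-2-methylpent-4-ene-1,2-diol | C[C@](CO)(CC(Br)=C)O | intermediate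
8 | (R)-4-bromo-2-hydroxy-2-methylpent-4-enal | C[C@](C=O)(CC(Br)=C)O | intermediate
9 | methyl bis(2,2,2-trifluoroethyl)phosphonoacetate | COC(=O)CP(=O)(OCC(F)(F)F)OCC(F)(F)F | starting material
10 | methyl (2Z,4R)-6-bromo-4-hydroxy-4-methylhepta-2,6-dienoate | C[C@@](O)(CC(Br)=C)/C=C\C(=O)OC | intermediate
11 | (R)-5-(2-bromoprop-2-en-1-yl)-5-methylfuran-2(5H)-one | C[C@@]1(CC(Br)=C)C=CC(=O)O1 | intermediate
12 | phenethylmagnesium chloride | Cl[Mg]CCc1ccccc1 | starting material
13 | 8-bromooct-1-ene | C=CCCCCCCBr | starting material
14 | 10-phenyldec-1-ene | C=CCCCCCCCCc1ccccc1 | intermediate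
15 | B-(10-phenyldecyl)-9-borabicyclo[3.3.1]nonane | C(CCCCCCCCCc1ccccc1)B1C2CCCC1CCC2 | intermediate
16 | (R)-5-methyl-5-(2-methylidene-12-phenyldodecyl)furan-2(5H)-one | C[C@@]1(CC(=C)CCCCCCCCCCc2ccccc2)C=CC(=O)O1 | intermediate
17 | C6 carbonyl oxide of the butenolide | C[C@@]1(CC(=[O+][O-])CCCCCCCCCCc2ccccc2)C=CC(=O)O1 | intermediate
18 | (5R)-5-(2-hydroperoxy-2-methoxy-12-phenyldodecyl)-5-methylfuran-2(5H)-one, both C6 epimers | C[C@@]1(CC(OC)(OO)CCCCCCCCCCc2ccccc2)C=CC(=O)O1 | intermediate
19 | (4aR,7aR)-3-methoxy-4a-methyl-3-(10-phenyldecyl)tetrahydrofuro[3,2-c][1,2]dioxin-6(3H)-one, both C6 epimers | COC1(CCCCCCCCCCc2ccccc2)C[C@@]2(C)OC(=O)C[C@H]2OO1 | intermediate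
20 | ring A peroxycarbenium triflate (C6=O1 cation, C3 and C4 as in 19) | C1(CCCCCCCCCCc2ccccc2)C[C@@]2(C)OC(=O)C[C@H]2O[O+]=1.[O-]S(=O)(=O)C(F)(F)F | intermediate
21 | (3R,4aR,7aR)-3,4a-dimethyl-3-(10-phenyldecyl)tetrahydrofuro[3,2-c][1,2]dioxin-6(3H)-one | C[C@@]1(CCCCCCCCCCc2ccccc2)C[C@@]2(C)OC(=O)C[C@H]2OO1 | target

Total step count: 10
Longest linear sequence: 9 (steps 1–5 and 7–10)

Steps most likely to fail

**Step 10 (Proposed new method).**
- What may go wrong: the cation may lose a proton from C5 or C1'. The Lewis acid may ionise the C6–O1 bond instead of the C6–OMe bond and open ring A. The zinc alkyl may attack the O–O bond, or facial selectivity may be poor.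
- Fallback (known chemistry): it sets out from alkene 16 and keeps the =CH2 carbon as the C6 methyl. Mukaiyama–Isayama peroxidation (Co(thd)2 cat., O2, Et3SiH, 1,2-dichloroethane, rt) should transfer a hydrogen atom to the =CH2 terminus, and O2 should capture the tertiary C6 radical to give the triethylsilyl peroxide F1. HF·pyridine in THF should free the tertiary hydroperoxide F2. Et2NH in CF3CH2OH should then close ring A as in step 9.
- Limitation: C6 is not controlled on this path, so the target would have to be separated by chromatography from its C6 epimer F3. The fallback comes back to the route at 21.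

**Step 7 (key step).**
- What may go wrong: the vinylpalladium species may be diverted by carbopalladation of the butenolide alkene. The aqueous base may open or add to the lactone, or transmetalation next to the neopentyl-type C5 may be slow enough for protodebromination to compete.
- Fallback: it changes the order of events so that the union is made before any electrophilic alkene exists. It sets out from diol 7, which is coupled with borane 15 to give the chain-bearing diol F4. IBX oxidation should give the hydroxy aldehyde F5. Still–Gennari olefination should give the Z-enoate F6, which lactonises under mild acid. The fallback comes back to the route at 16.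

**Step 8.**
- What may go wrong: the primary ozonide may cleave in the other sense (ketone plus formaldehyde oxide). The carbonyl oxide may be trapped by the lactone carbonyl instead of methanol, or ozone may start to consume the butenolide alkene.
- Fallback: it separates cleavage from peroxide installation. It sets out from 16. Lemieux–Johnson cleavage (OsO4 cat., NaIO4, 2,6-lutidine, dioxane/H2O) should give the methylene ketone F7. Acid-catalysed perketalisation (urea·H2O2, Sc(OTf)3 cat., MeOH, rt) should then convert the C6 carbonyl into the α-methoxy hydroperoxide. The fallback comes back to the route at 18.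

Further compounds
F1 | step 10 | (5R)-5-methyl-5-[2-methyl-12-phenyl-2-(triethylsilylperoxy)dodecyl]furan-2(5H)-one, both C6 epimers | C[C@@]1(CC(C)(OO[Si](CC)(CC)CC)CCCCCCCCCCc2ccccc2)C=CC(=O)O1
F2 | step 10 | (5R)-5-(2-hydroperoxy-2-methyl-12-phenyldodecyl)-5-methylfuran-2(5H)-one, both C6 epimers | C[C@@]1(CC(C)(OO)CCCCCCCCCCc2ccccc2)C=CC(=O)O1
F3 | step 10 | C6 epimer of the target, (3S,4aR,7aR)-3,4a-dimethyl-3-(10-phenyldecyl)tetrahydrofuro[3,2-c][1,2]dioxin-6(3H)-one | C[C@]1(CCCCCCCCCCc2ccccc2)C[C@@]2(C)OC(=O)C[C@H]2OO1
F4 | step 7 | (R)-2-methyl-4-methylidene-14-phenyltetradecane-1,2-diol | C[C@](CO)(CC(=C)CCCCCCCCCCc1ccccc1)O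
F5 | step 7 | (R)-2-hydroxy-2-methyl-4-methylidene-14-phenyltetradecanal | C[C@](C=O)(CC(=C)CCCCCCCCCCc1ccccc1)O
F6 | step 7 | methyl (2Z,4R)-4-hydroxy-4-methyl-6-methylidene-16-phenylhexadec-2-enoate | C[C@@](O)(CC(=C)CCCCCCCCCCc1ccccc1)/C=C\C(=O)OC
F7 | step 8 | (R)-5-methyl-5-(2-oxo-12-phenyldodecyl)furan-2(5H)-one | C[C@@]1(CC(=O)CCCCCCCCCCc2ccccc2)C=CC(=O)O1
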